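**Plan** (drimane numbering: ring A = C1–C5 and C10; ring B = C5–C10; C11 on C9, C12 on C8)
- Cuts: the C1–O acyl bond first, then both formyl groups back to a C11/C12 dimethyl ester, then ring B at C7–C8 and C9–C10 (retro-[4+2]).
- Enabling feature: in ring B the carbonyl-bearing carbons C8 and C9 are adjacent, and C9 is bonded to the quaternary C10, which adjoins the oxygenated stereocentre C1. C8≡C9 is therefore a but-2-ynedioate, and C10=C5–C6=C7 is a 1-vinylcyclohexene diene of ring A with the allylic C1–O next to its reacting terminus.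
- Forward order: ring A is made first (2-methylcyclohexane-1,3-dione, vinylogous ester, gem-dimethylation, vinyl addition with carbonyl transposition, enantioselective reduction at C1). Ring B is closed last by the cycloaddition; a prototropic shift and a hydrogenation then place the C7=C8 bond. Reduction, selective silylation, esterification at O1, desilylation and double oxidation finish the route.
- Stereochemistry: C1 by reagent control (CBS reduction); C10 from C1 (addition anti to the C1 acyloxy group); C9 by protonation and C5 by hydrogenation, both anti to the C10 methyl; the E alkene comes with the commercial acid.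

Key step: step 6

**Route**

Step 1
Reactants: 1 2-methylcyclohexane-1,3-dione
Product: 2 3-isobutoxy-2-methylcyclohex-2-en-1-one
Conditions: i-BuOH, TsOH (catalytic), toluene, reflux, Dean–Stark trap
Reagents that add atoms: 2-methylpropan-1-ol, CC(C)CO
Why: acid-catalysed enol ether formation from the symmetric cyclic 1,3-diketone with azeotropic removal of water gives the single vinylogous ester needed for Stork–Danheiser chemistry.

Step 2
Reactants: 2 3-isobutoxy-2-methylcyclohex-2-en-1-one
Product: 4 3-isobutoxy-2,6,6-trimethylcyclohex-2-en-1-one, via monomethyl enol ether 3 (not isolated)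
Conditions: LiN(i-Pr)2, THF, −78 °C; MeI, −78 to 0 °C; then LiN(i-Pr)2, −78 °C; MeI, to rt (one flask)
Reagents that add atoms: iodomethane, CI
Why: kinetic deprotonation of a vinylogous ester takes place at the α′ carbon (C6), so two successive enolate methylations (Stork–Danheiser alkylation) install the gem-dimethyl group that becomes C4 of the target, and no stereocentre remains.

Step 3
Reactants: 4 3-isobutoxy-2,6,6-trimethylcyclohex-2-en-1-one
Product: 6 2,4,4-trimethyl-3-vinylcyclohex-2-en-1-one, via tertiary allylic carbinol 5 (not isolated)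
Conditions: CH2=CHMgBr, THF, 0 °C to rt; then 1 M HCl, THF, rt
Reagents that add atoms: vinylmagnesium bromide, C=C[Mg]Br; water, O
Why: 1,2-addition of the Grignard reagent to the vinylogous ester carbonyl (no α-hydrogen on its quaternary side) followed by acid hydrolysis of the enol ether with loss of water (Stork–Danheiser transposition) moves the carbonyl to the former enol ether carbon and gives the cross-conjugated dienone.

Step 4
Reactants: 6 2,4,4-trimethyl-3-vinylcyclohex-2-en-1-one
Product: 7 (R)-2,4,4-trimethyl-3-vinylcyclohex-2-en-1-ol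
Conditions: (S)-Me-CBS oxazaborolidine ((S)-1-methyl-3,3-diphenyltetrahydro-1H,3H-pyrrolo[1,2-c][1,3,2]oxazaborole, 20 mol %), catecholborane, toluene, −78 to −40 °C; MeOH quench, aqueous work-up
Reagents that add atoms: none
Why: Corey–Bakshi–Shibata reduction in which the tetrasubstituted alkenyl carbon is the large group and the ring CH2 the small one, so the (S)-catalyst should deliver hydride to give the (R)-alcohol that becomes C1 of the target; catecholborane is chosen because it should not hydroborate the diene at low temperature.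

Step 5
Reactants: 7 (R)-2,4,4-trimethyl-3-vinylcyclohex-2-en-1-ol
Product: 8 (R)-2,4,4-trimethyl-3-vinylcyclohex-2-en-1-yl pivalate
Conditions: PivCl, Et3N, DMAP (catalytic), CH2Cl2, 0 °C to rt
Reagents that add atoms: pivaloyl chloride, CC(C)(C)C(=O)Cl
Why: DMAP-catalysed acylation of the secondary allylic alcohol gives an ester that should tolerate the thermal, amine-base and hydrogenation steps, acts as the bulky face-shielding group next to the diene terminus, and is removed later by LiAlH4 without a separate operation.

Step 6
Reactants: 8 (R)-2,4,4-trimethyl-3-vinylcyclohex-2-en-1-yl pivalate, 9 dimethyl but-2-ynedioate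
Product: 10 dimethyl (1R,10S)-1-(pivaloyloxy)drima-5,8-diene-11,12-dioate (1β-pivaloyloxy, 10β-methyl)
Conditions: 9 (2 equiv), BHT (catalytic), toluene, 110 °C, sealed tube
Reagents that add atoms: none
Why: The mechanism is a concerted, thermally allowed suprafacial [4+2] cycloaddition in which the s-cis diene C10=C5–C6=C7 of ring A is spanned by the alkyne C8≡C9 of 9, so that the C7–C8 and C9–C10 bonds form together and a cyclohexa-1,4-diene with C5=C6 and C8=C9 results. The closest known reaction type is the thermal Diels–Alder reaction of 2,6,6-trimethyl-1-vinylcyclohexenes with acetylenedicarboxylates. Ring B is closed by an intermolecular [4+2] annulation onto the pre-formed ring A, and no other ring is formed. The only new stereocentre, the quaternary C10, is controlled by the C1 stereocentre: the pivaloyloxy group is held pseudoaxial by A(1,2) strain with the C10 methyl, and the dienophile should bond to C10 on the opposite face, which places the methyl cis to the C1 oxygen as in the target. The step needs facial selectivity only, because 9 is symmetric (no regiochemical question), an alkyne has no endo or exo mode, and the electron-poor alkyne pairs with the alkyl-rich diene in normal electron demand.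

Step 7
Reactants: 10 dimethyl (1R,10S)-1-(pivaloyloxy)drima-5,8-diene-11,12-dioate
Product: 11 dimethyl (1R,9R,10R)-1-(pivaloyloxy)drima-5,7-diene-11,12-dioate (9α-H, ester on C9 β)
Conditions: DBU, THF, rt, stopped at full conversion
Reagents that add atoms: none
Why: base-mediated prototropic shift through the extended dienolate formed by removal of a doubly allylic C7 proton moves the C8=C9 bond to C7=C8, in linear conjugation with C5=C6 and the C12 ester, and protonation at C9 should take place anti to the C10 methyl to give the 9α-H configuration.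

Step 8
Reactants: 11 dimethyl (1R,9R,10R)-1-(pivaloyloxy)drima-5,7-diene-11,12-dioate
Product: 12 dimethyl (1R,5S,9R,10S)-1-(pivaloyloxy)drim-7-ene-11,12-dioate (trans-fused, 5α-H)
Conditions: H2 (1 atm), Pd/C (10 wt %), EtOAc, rt
Reagents that add atoms: none
Why: heterogeneous hydrogenation should saturate the terminal C5=C6 bond of the dienoate from the α-face, opposite the C10 methyl, which sets C5 and the trans ring fusion, while the ester-bearing trisubstituted C7=C8 bond and the pivalate remain.

Step 9
Reactants: 12 dimethyl (1R,5S,9R,10S)-1-(pivaloyloxy)drim-7-ene-11,12-dioate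
Product: 13 (1R,5S,9S,10S)-drim-7-ene-1,11,12-triol
Conditions: LiAlH4, THF, 0 °C to rt; H2O, aqueous NaOH work-up
Reagents that add atoms: none
Why: LiAlH4 reduces both methyl esters (the enoate by 1,2-addition to the allylic alcohol) and cleaves the pivalate in the same operation without touching any stereocentre; the descriptor at C9 changes only through the priority rules.

Step 10
Reactants: 13 (1R,5S,9S,10S)-drim-7-ene-1,11,12-triol
Product: 14 (1R,5S,9S,10S)-11,12-bis(tert-butyldimethylsilyloxy)drim-7-en-1-ol
Conditions: TBSCl (2.2 equiv), imidazole, CH2Cl2, 0 °C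
Reagents that add atoms: tert-butyldimethylsilyl chloride, CC(C)(C)[Si](C)(C)Cl
Why: silylation is strongly selective for the two primary hydroxyls over the secondary C1 hydroxyl, which is flanked by the quaternary C10.

Step 11
Reactants: 14 (1R,5S,9S,10S)-11,12-bis(tert-butyldimethylsilyloxy)drim-7-en-1-ol, 15 (E)-4-methoxycinnamic acid
Product: 17 (1R,5S,9S,10S)-11,12-bis(tert-butyldimethylsilyloxy)drim-7-en-1-yl (E)-4-methoxycinnamate, via mixed anhydride 16 (not isolated)
Conditions: 15, 2,4,6-trichlorobenzoyl chloride, Et3N, THF, rt; then 14, DMAP, toluene, 60 °C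
Reagents that add atoms: none
Why: Yamaguchi esterification, in which DMAP attacks the less hindered cinnamoyl carbonyl of the mixed anhydride to give an acylpyridinium ion that should acylate the hindered equatorial C1 hydroxyl with retention at C1 and of the E alkene.

Step 12
Reactants: 17 (1R,5S,9S,10S)-11,12-bis(tert-butyldimethylsilyloxy)drim-7-en-1-yl (E)-4-methoxycinnamate
Product: 18 (1R,5S,9S,10S)-11,12-dihydroxydrim-7-en-1-yl (E)-4-methoxycinnamate
Conditions: HF·pyridine, pyridine, THF, 0 °C to rt
Reagents that add atoms: none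
Why: buffered fluoride cleavage of the two primary silyl ethers should leave the cinnamate ester and the trisubstituted alkene untouched.

Step 13
Reactants: 18 (1R,5S,9S,10S)-11,12-dihydroxydrim-7-en-1-yl (E)-4-methoxycinnamate
Product: 20 (1R,5S,9R,10S)-11,12-dioxodrim-7-en-1-yl (E)-4-methoxycinnamate (the target), via bis(alkoxysulfonium) salt 19 (not isolated)
Conditions: (COCl)2, DMSO, CH2Cl2, −78 °C; then Et3N, −78 to −30 °C; cold pH 7 buffer
Reagents that add atoms: none
Why: Swern oxidation, in which both primary hydroxyls are converted into alkoxysulfonium ions before the base is added, so that no hydroxy aldehyde can close to a lactol and be oxidised on to a lactone, and the cold quench limits epimerisation of the formyl-bearing C9.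

**Compound list**

1 | 2-methylcyclohexane-1,3-dione | CC1C(=O)CCCC1=O | starting material
2 | 3-isobutoxy-2-methylcyclohex-2-en-1-one | CC1=C(OCC(C)C)CCCC1=O | intermediate
3 | 3-isobutoxy-2,6-dimethylcyclohex-2-en-1-one (racemic) | CC1CCC(OCC(C)C)=C(C)C1=O | intermediate
4 | 3-isobutoxy-2,6,6-trimethylcyclohex-2-en-1-one | CC1=C(OCC(C)C)CCC(C)(C)C1=O | intermediate
5 | 3-isobutoxy-2,6,6-trimethyl-1-vinylcyclohex-2-en-1-ol (racemic) | C=CC1(O)C(C)=C(OCC(C)C)CCC1(C)C | intermediate
6 | 2,4,4-trimethyl-3-vinylcyclohex-2-en-1-one | C=CC1=C(C)C(=O)CCC1(C)C | intermediate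
7 | (R)-2,4,4-trimethyl-3-vinylcyclohex-2-en-1-ol | O[C@@H]1CCC(C)(C)C(C=C)=C1C | intermediate
8 | (R)-2,4,4-trimethyl-3-vinylcyclohex-2-en-1-yl pivalate | CC(C)(C)C(=O)O[C@@H]1CCC(C)(C)C(C=C)=C1C | intermediate
9 | dimethyl but-2-ynedioate | COC(=O)C#CC(=O)OC | starting material
10 | dimethyl (1R,10S)-1-(pivaloyloxy)drima-5,8-diene-11,12-dioate | CC(C)(C)C(=O)O[C@@H]1CCC(C)(C)C2=CCC(C(=O)OC)=C(C(=O)OC)[C@@]12C | intermediate
11 | dimethyl (1R,9R,10R)-1-(pivaloyloxy)drima-5,7-diene-11,12-dioate | CC(C)(C)C(=O)O[C@@H]1CCC(C)(C)C2=CC=C(C(=O)OC)[C@H](C(=O)OC)[C@@]12C | intermediate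
12 | dimethyl (1R,5S,9R,10S)-1-(pivaloyloxy)drim-7-ene-11,12-dioate | CC(C)(C)C(=O)O[C@@H]1CCC(C)(C)[C@@H]2CC=C(C(=O)OC)[C@H](C(=O)OC)[C@@]12C | intermediate
13 | (1R,5S,9S,10S)-drim-7-ene-1,11,12-triol | O[C@@H]1CCC(C)(C)[C@@H]2CC=C(CO)[C@H](CO)[C@@]12C | intermediate
14 | (1R,5S,9S,10S)-11,12-bis(tert-butyldimethylsilyloxy)drim-7-en-1-ol | O[C@@H]1CCC(C)(C)[C@@H]2CC=C(CO[Si](C)(C)C(C)(C)C)[C@H](CO[Si](C)(C)C(C)(C)C)[C@@]12C | intermediate
15 | (E)-4-methoxycinnamic acid | COc1ccc(/C=C/C(=O)O)cc1 | starting material
16 | (E)-4-methoxycinnamic 2,4,6-trichlorobenzoic anhydride | COc1ccc(/C=C/C(=O)OC(=O)c2c(Cl)cc(Cl)cc2Cl)cc1 | intermediate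
17 | (1R,5S,9S,10S)-11,12-bis(tert-butyldimethylsilyloxy)drim-7-en-1-yl (E)-4-methoxycinnamate | COc1ccc(/C=C/C(=O)O[C@@H]2CCC(C)(C)[C@@H]3CC=C(CO[Si](C)(C)C(C)(C)C)[C@H](CO[Si](C)(C)C(C)(C)C)[C@@]23C)cc1 | intermediate
18 | (1R,5S,9S,10S)-11,12-dihydroxydrim-7-en-1-yl (E)-4-methoxycinnamate | COc1ccc(/C=C/C(=O)O[C@@H]2CCC(C)(C)[C@@H]3CC=C(CO)[C@H](CO)[C@@]23C)cc1 | intermediate
19 | 11,12-bis(dimethylsulfoniooxy) derivative of 18, dichloride | COc1ccc(/C=C/C(=O)O[C@@H]2CCC(C)(C)[C@@H]3CC=C(CO[S+](C)C)[C@H](CO[S+](C)C)[C@@]23C)cc1.[Cl-].[Cl-] | intermediate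
20 | (1R,5S,9R,10S)-11,12-dioxodrim-7-en-1-yl (E)-4-methoxycinnamate | COc1ccc(/C=C/C(=O)O[C@@H]2CCC(C)(C)[C@@H]3CC=C(C=O)[C@H](C=O)[C@@]23C)cc1 | target

**Totals and risks**

Total step count: 13. Longest linear sequence: 13 steps (1 to 20); 9 and 15 enter as commercial compounds.

Steps most likely to fail:

Step 6. The pivaloyloxy group may discriminate the two diene faces incompletely, and the hindered diene may add slowly enough for a thermal 1,5-hydrogen shift to compete. The fallback sets out from 7 and replaces the ester by a bulky, non-polar silyl ether as the shielding group, which also makes the diene more electron-rich. Silylation (TBSCl, imidazole, DMF) would give (R)-tert-butyldimethyl[(2,4,4-trimethyl-3-vinylcyclohex-2-en-1-yl)oxy]silane F1. Cycloaddition of this diene and 9 (toluene, 110 °C) should give dimethyl (1R,10S)-1-(tert-butyldimethylsilyloxy)drima-5,8-diene-11,12-dioate F2. HF·pyridine in THF would give dimethyl (1R,10S)-1-hydroxydrima-5,8-diene-11,12-dioate F3, which is acylated at once (PivCl, Et3N, DMAP) and comes back to the route at 10.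

Step 7. Under the equilibrating amine base, C9 may epimerise toward the isomer with the ester on the α-face (relief of the contact between the C9 ester and the C1 pivaloyloxy group), and the double bonds may migrate further.

Step 11. Acylation of the hindered C1 hydroxyl may be slow, so that the mixed anhydride decomposes or a silyl group migrates. The fallback sets out from 14 and builds the cinnamate on the molecule. Esterification with the small 2-(diethoxyphosphoryl)acetic acid (DCC, catalytic DMAP, CH2Cl2) would give (1R,5S,9S,10S)-11,12-bis(tert-butyldimethylsilyloxy)drim-7-en-1-yl 2-(diethoxyphosphoryl)acetate F4. Horner–Wadsworth–Emmons olefination with 4-methoxybenzaldehyde under Masamune–Roush conditions (LiCl, DBU, MeCN) should form the E alkene and comes back to the route at 17.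

**Further compounds**

F1 | step 6 | (R)-tert-butyldimethyl[(2,4,4-trimethyl-3-vinylcyclohex-2-en-1-yl)oxy]silane | CC(C)(C)[Si](C)(C)O[C@@H]1CCC(C)(C)C(C=C)=C1C
F2 | step 6 | dimethyl (1R,10S)-1-(tert-butyldimethylsilyloxy)drima-5,8-diene-11,12-dioate | CC(C)(C)[Si](C)(C)O[C@@H]1CCC(C)(C)C2=CCC(C(=O)OC)=C(C(=O)OC)[C@@]12C
F3 | step 6 | dimethyl (1R,10S)-1-hydroxydrima-5,8-diene-11,12-dioate | O[C@@H]1CCC(C)(C)C2=CCC(C(=O)OC)=C(C(=O)OC)[C@@]12C
F4 | step 11 | (1R,5S,9S,10S)-11,12-bis(tert-butyldimethylsilyloxy)drim-7-en-1-yl 2-(diethoxyphosphoryl)acetate | CCOP(=O)(OCC)CC(=O)O[C@@H]1CCC(C)(C)[C@@H]2CC=C(CO[Si](C)(C)C(C)(C)C)[C@H](CO[Si](C)(C)C(C)(C)C)[C@@]12C
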